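## Analysis of the target

Lower-case locants are used for atoms: ring A has a1 (CH carrying the linker CH2), a2 (CH carrying isopropenyl), a3 and a4 (CH2), a5 (methyl-bearing epoxide carbon) and a6 (epoxide CH); ring B has b1 (CH on the linker), b2, b3, b4 (C(CH3)OH), b5 (CHBr) and b6; the rings are joined as a1–CH2–C(=CH2)–b1. The seven stereocentres fall into two clusters. In ring A (a1 R, a2 S, a5 S, a6 R) the linker and the isopropenyl group are trans, and the epoxide oxygen lies on the face of the linker substituent. In ring B (b1 R, b4 S, b5 R) the hydroxyl, the bromine and the side chain are all cis, with OH axial and Br equatorial. The clusters are separated by the sp2 linker carbon, so neither ring can relay its configuration to the other. The sensitive groups are the trisubstituted epoxide (acid opens it at a5), the cis bromohydrin (an alkoxide next to the bromide invites ring contraction) and three alkenes that an oxidant must tell apart. Bromonium chemistry gives only trans bromohydrins, and peracid or halohydrin routes do not favour the epoxide face syn to the a1 substituent, so both have to be solved by other means. The strategy rests on one feature: with a temporary carbonyl at a4, ring A is a 2-methylcyclohex-2-enone (a5(CH3)=a6 conjugated to a4) in which a6 is an aldehyde carbon, a1 its α-carbon, and a2 the β-carbon of an ethyl ketone that carries an ester in place of isopropenyl.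

## Retrosynthetic reasoning

The two C–O bonds of the epoxide in 24 are cut first, giving triene 23. The epoxide is the most labile group and is best made last, on a substrate with no further acid, fluoride or organometallic steps ahead. The forward step must choose the trisubstituted alkene and the face syn to the a1 substituent, which calls for reagent control.

The isopropenyl group of 23 (carried as silyl ether 22) is traced through methyl ketone 21 and Weinreb amide 20 to ester 19, cutting first C=CH2 and then C–CH3. An ester at a2 is what the ring construction needs as an activating group, and it makes a2 epimerisable, so the trans arrangement is the resting state throughout.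

The a4 methylene of 19 is traced to allylic carbonate 18, alcohol 17 and enone 16. This puts back the carbonyl that makes ring A a cyclohexenone. The forward sequence must remove that oxygen without moving the a5=a6 alkene.

Enone 16 is cut at a1–a2 and a5=a6, giving aldehyde 10 and keto-enoate 13. No other pair of cuts opens ring A into an aldehyde α-carbon and a doubly activated alkene. Ring B and the linker already sit in 10, so the union of the two halves and the construction of ring A are one operation. The forward step must set a1 by a catalyst, because ring B is too far away to help.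

Keto-enoate 13 is cut at its alkene into glyoxylate 11 and stabilised ylide 12, an olefination that gives the E isomer.

Aldehyde 10 is traced through ester 9 to allylic alcohol 7 by a retro-[3,3] shift that cuts the bond between the future a1 and the linker CH2. Alcohol 7 comes from the isopropenyl group of silyl ether 6 by allylic hydroxylation, so the whole chain grows from a terpene side chain and b1 is never touched.

Silyl ether 6 comes from cis bromohydrin 5, and the C–Br bond of 5 is cut back to cyclic sulfate 3 of diol 1. Diol 1 supplies b1 and b4 from the chiral pool, and an SN2 inversion at b5 is the only way to place bromine cis to the hydroxyl.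

## Alternatives that were turned down

Alternative 1: The epoxide C–O bonds are traced to a cis-fused iodolactone A2, formed from the ring A acetic acid A1. In the forward step an iodonium ion forms on a5=a6 and the tethered carboxylate closes onto a6 from its own face, leaving iodine anti at a5; releasing the a6 alkoxide later displaces the tertiary iodide and gives the epoxide on the tether face. In its favour, the epoxide face is fixed by the substrate, with no chiral reagent and no competition from a distant alkene. On this point it is stronger than the chosen route. Against it, A1 must first be made with the trans a1/a2 pair in one enantiomer, the isopropenyl group can capture the carboxylate in a Markovnikov six-membered closure, and the tertiary iodide is prone to elimination. The acid carbon must also be joined afterwards to b1, a secondary stereogenic carbon of a ring that holds a base-sensitive bromide, so ring B would have to be built after the union. The chosen strategy offers instead a catalytic step that builds ring A with both carbon stereocentres on a linker already attached to a finished ring B.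

Alternative 2: Ring A is cut at a5=a6 to the acyclic diene A3, and ring-closing metathesis with the second-generation Grubbs catalyst gives cyclohexene A4 with loss of a volatile C3 alkene. In its favour, the closure is reliable, the alkene position is unambiguous, and no oxygen has to be placed at a4 and removed again; on these points it is as strong as or stronger than the chosen route. Against it, the anti a1/a2 pair must be set in an open chain by separate stereoselective steps, the isopropenyl group is a third alkene in the metathesis substrate, and A4 carries only a protected carbinol. The bond from the linker carbon to the ring B alkene is still to be made, and the epoxide face problem is unchanged. The chosen route is more convergent and sets a1 and a2 in the ring-forming step.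

Alternative 3: Ring B is cut at b1–b6 and b2–b3; vinyl ketone A5 and silyloxydiene A6 combine on heating to the silyl enol ether A7. In its favour, the cycloaddition gives the 1,4-relationship of the acyl and oxygen groups in one step, the enol ether fixes the later bromination at b5, and methyl addition anti to an α-bromine would give a cis bromohydrin. Against it, b1 forms as both epimers, and nothing in ring A can decide the absolute sense of b4 and b5, so two diastereomeric series result even if b1 is equilibrated through the ketone. The chosen route takes b1 and b4 from diol 1 and creates b5 by a stereospecific inversion.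

Key step: step 8

Remark: RB stands for the (1R,3R,4S)-3-bromo-4-methyl-4-(triethylsilyloxy)cyclohexyl group.
Remark: ylide 12 is taken as purchasable; it is a stabilised ylide of the kind made routinely from an α-haloketone and PPh3.
Remark: 17 and 18 are drawn as the a4 epimer expected from axial hydride delivery; either epimer serves, because this centre is removed in step 11.

Step 1
Reactants: 1 (1S,2S,4R)-limonene-1,2-diol
Product: 3 trans-fused cyclic sulfate (3aS,6R,7aS)-3a-methyl-6-(prop-1-en-2-yl)hexahydro-1,3,2-benzodioxathiole 2,2-dioxide, via cyclic sulfite 2 (not isolated)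
Conditions: SOCl2, Et3N, CH2Cl2, 0 °C; crude sulfite washed and redissolved; then RuCl3·3H2O (0.5 mol%), NaIO4, MeCN/CCl4/H2O, 0 °C, short contact
Reagents that add atoms: thionyl chloride O=S(Cl)Cl; sodium periodate [Na+].[O-]I(=O)(=O)=O
Why: Cyclic sulfite formation and oxidation at sulfur activate the diol without touching a stereocentre; the ring must flip to put both C–O bonds equatorial, and catalytic RuO4 should oxidise sulfur much faster than the isolated isopropenyl group if contact is brief.

Step 2
Reactants: 3 cyclic sulfate
Product: 5 (1S,2R,4R)-2-bromo-1-methyl-4-(prop-1-en-2-yl)cyclohexan-1-ol, via lithium alkyl sulfate 4 (not isolated)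
Conditions: LiBr, THF, 50 °C; then H2SO4 (cat.), H2O (2 equiv), THF, rt
Reagents that add atoms: lithium bromide [Li+].[Br-]
Why: Bromide opens the cyclic sulfate by SN2 at the secondary carbon b5 with inversion, since the tertiary b4 has no open rear side, which turns the trans diol into the cis bromohydrin; the tertiary sulfate monoester is then hydrolysed at the S–O bond, so b4 keeps its configuration.

Step 3
Reactants: 5 cis bromohydrin
Product: 6 {[(1S,2R,4R)-2-bromo-1-methyl-4-(prop-1-en-2-yl)cyclohexyl]oxy}triethylsilane
Conditions: Et3SiOSO2CF3, 2,6-lutidine, CH2Cl2, −78 to 0 °C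
Reagents that add atoms: triethylsilyl trifluoromethanesulfonate CC[Si](CC)(CC)OS(=O)(=O)C(F)(F)F
Why: A silyl triflate with a hindered base silylates the tertiary alcohol; the triethylsilyl ether prevents alkoxide formation next to the cis bromide in the basic steps ahead and is sturdier towards acid than a trimethylsilyl ether.

Step 4
Reactants: 6 silyl ether
Product: 7 2-(RB)prop-2-en-1-ol
Conditions: SeO2 (0.3 equiv), t-BuOOH, CH2Cl2, 0 °C to rt, stopped at partial conversion with recovery of 6
Reagents that add atoms: tert-butyl hydroperoxide CC(C)(C)OO (terminal oxidant); selenium dioxide O=[Se]=O (transfers the oxygen)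
Why: Allylic hydroxylation by ene reaction and [2,3]-sigmatropic shift should take place at the methyl group of the isopropenyl unit rather than at the ring methine b1; stopping early limits over-oxidation to the enal.

Step 5
Reactants: 7 allylic alcohol
Product: 9 ethyl 4-(RB)pent-4-enoate, via allyl ketene acetal 8 (not isolated)
Conditions: CH3C(OEt)3 (excess), EtCO2H (cat.), 135–140 °C, EtOH distilled off
Reagents that add atoms: triethyl orthoacetate CCOC(C)(OCC)OCC
Why: Johnson–Claisen rearrangement: acid-catalysed exchange gives ketene acetal 8, whose [3,3] shift forms the C–C bond at the alkene terminus and leaves the 1,1-disubstituted linker alkene, adding the two carbons that become a1 and a6.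

Step 6
Reactants: 9 ester
Product: 10 4-(RB)pent-4-enal
Conditions: i-Bu2AlH (1.1 equiv), CH2Cl2, −78 °C; aq. KNaC4H4O6
Reagents that add atoms: none
Why: Partial reduction of the ester stops at the aluminium hemiacetal at low temperature and releases the aldehyde on work-up; bromide, silyl ether and alkene are inert under these conditions.

Step 7
Reactants: 11 ethyl glyoxylate; 12 1-(triphenylphosphoranylidene)butan-2-one
Product: 13 ethyl (E)-4-oxohex-2-enoate
Conditions: CH2Cl2, 0 °C to rt
Reagents that add atoms: none
Why: Wittig reaction of a ketone-stabilised ylide with the reactive glyoxylate aldehyde should give the E alkene.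

Step 8
Reactants: 10 aldehyde; 13 keto-enoate
Product: 16 ethyl (1S,2S)-4-methyl-5-oxo-2-[2-(RB)prop-2-en-1-yl]cyclohex-3-ene-1-carboxylate, via Michael adduct 14 (not isolated), via aldol 15 (not isolated)
Conditions: 13 (1.5 equiv), (S)-α,α-diphenylprolinol trimethylsilyl ether (20 mol%), 4-nitrophenol (20 mol%), toluene, 0 °C to rt; then p-TsOH·H2O (0.5 equiv), rt
Reagents that add atoms: none
Why: The amine condenses with the aldehyde, not the ketone, to give the E enamine, which adds through the face away from the diphenyl(silyloxy)methyl group to the alkene carbon of 13 that is β to the ketone, forming a1–a2 and, after hydrolysis, adduct 14. Acid then enolises the ethyl ketone towards its CH2 group, which adds to the aldehyde carbon to give aldol 15, and loss of water gives the conjugated a5=a6 enone 16. The closest known reaction type is the diarylprolinol silyl ether-catalysed Michael addition of aldehydes to γ-keto-α,β-unsaturated esters and vinyl ketones followed by intramolecular aldol condensation to cyclohexenones. Ring A closes in the 6-(enolexo)-exo-trig mode; the other enol of the ketone, or the aldehyde enol attacking the ketone, would give four-membered rings. The a1 centre is set by the catalyst, and the (S) amine gives the required sense by analogy with its known additions to nitroalkenes. The a2 centre follows from the syn topicity of the open transition state and, being α to the ester, is also held trans by equilibration. The step needs attack β to the ketone, not β to the ester, and the stronger acceptor character of the ketone secures this. Ring B is too far away to influence the enamine face, so the stereochemical outcome depends on the catalyst alone.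

Step 9
Reactants: 16 enone ester
Product: 17 ethyl (1S,2S,5R)-5-hydroxy-4-methyl-2-[2-(RB)prop-2-en-1-yl]cyclohex-3-ene-1-carboxylate
Conditions: NaBH4, CeCl3·7H2O, MeOH, −40 to 0 °C
Reagents that add atoms: none
Why: Luche reduction adds hydride to the enone carbonyl only and leaves the ester, bromide and silyl ether untouched; axial delivery should favour the carbinol cis to the ester, but this centre is temporary.

Step 10
Reactants: 17 allylic alcohol
Product: 18 ethyl (1S,2S,5R)-5-[(methoxycarbonyl)oxy]-4-methyl-2-[2-(RB)prop-2-en-1-yl]cyclohex-3-ene-1-carboxylate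
Conditions: ClCO2Me, pyridine, DMAP (cat.), CH2Cl2, 0 °C
Reagents that add atoms: methyl chloroformate COC(=O)Cl
Why: Acylation of the secondary allylic alcohol gives the carbonate that palladium can ionise.

Step 11
Reactants: 18 allylic carbonate
Product: 19 ethyl (1S,2S)-4-methyl-2-[2-(RB)prop-2-en-1-yl]cyclohex-3-ene-1-carboxylate
Conditions: Pd(PPh3)4 (5 mol%), NaBH4, THF, 0 °C to rt
Reagents that add atoms: none
Why: Zerovalent palladium ionises the carbonate to an η3-allyl complex over a4–a5–a6, and borohydride should deliver hydride to the less hindered terminus a4 (next to CH2) rather than a6 (next to the substituted a1), so the alkene stays at a5=a6 (palladium-catalysed allylic hydrogenolysis). The secondary alkyl bromide and the ester should not react under these conditions.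

Step 12
Reactants: 19 ester
Product: 20 (1S,2S)-N-methoxy-N,4-dimethyl-2-[2-(RB)prop-2-en-1-yl]cyclohex-3-ene-1-carboxamide
Conditions: MeNH(OMe)·HCl, i-PrMgCl, THF, −20 to 0 °C
Reagents that add atoms: N,O-dimethylhydroxylamine hydrochloride CNOC.Cl
Why: The magnesium amide made in the flask converts the ester directly into the Weinreb amide; a2 is enolisable but already holds the more stable trans arrangement.

Step 13
Reactants: 20 Weinreb amide
Product: 21 1-{(1S,2S)-4-methyl-2-[2-(RB)prop-2-en-1-yl]cyclohex-3-en-1-yl}ethan-1-one
Conditions: MeMgBr, THF, 0 °C; aq. NH4Cl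
Reagents that add atoms: methylmagnesium bromide C[Mg]Br
Why: The Grignard reagent adds once, because the chelated tetrahedral intermediate survives until work-up, and gives the methyl ketone.

Step 14
Reactants: 21 methyl ketone
Product: 22 triethyl{[(1S,2R,4R)-2-bromo-1-methyl-4-{3-[(1S,6S)-3-methyl-6-(prop-1-en-2-yl)cyclohex-2-en-1-yl]prop-1-en-2-yl}cyclohexyl]oxy}silane
Conditions: Ph3PCH3Br, KOt-Bu, THF, 0 °C to rt
Reagents that add atoms: methyltriphenylphosphonium bromide C[P+](c1ccccc1)(c1ccccc1)c1ccccc1.[Br-]
Why: Wittig methylenation installs the isopropenyl group; any enolisation at a2 by the ylide returns the trans isomer, and the silyl ether keeps the bromohydrin safe from base.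

Step 15
Reactants: 22 silyl ether
Product: 23 (1S,2R,4R)-2-bromo-1-methyl-4-{3-[(1S,6S)-3-methyl-6-(prop-1-en-2-yl)cyclohex-2-en-1-yl]prop-1-en-2-yl}cyclohexan-1-ol
Conditions: Bu4NF, AcOH (1:1), THF, 0 °C to rt
Reagents that add atoms: none
Why: Fluoride cleaves the tertiary silyl ether; the acetic acid buffer keeps the freed alcohol protonated, so the cis bromohydrin does not undergo base-induced ring contraction, and no acid strong enough to protonate the alkenes is present.

Step 16
Reactants: 23 triene bromohydrin
Product: 24 (1S,2R,4R)-2-bromo-1-methyl-4-{3-[(1R,2R,3S,6S)-6-methyl-3-(prop-1-en-2-yl)-7-oxabicyclo[4.1.0]heptan-2-yl]prop-1-en-2-yl}cyclohexan-1-ol (CNP0213097.1)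
Conditions: 1,2:4,5-di-O-isopropylidene-β-D-erythro-hexo-2,3-diulo-2,6-pyranose (30 mol%), KHSO5 (as 2KHSO5·KHSO4·K2SO4, limiting), K2CO3, Bu4NHSO4 (cat.), MeCN/CH2(OMe)2/aq. Na2B4O7 buffer, pH 10.5, 0 °C
Reagents that add atoms: potassium peroxymonosulfate [K+].[O-]S(=O)(=O)OO
Why: Shi epoxidation: the chiral dioxirane should prefer the electron-rich trisubstituted a5=a6 alkene over the two 1,1-disubstituted ones. By the spiro transition-state model the D-fructose-derived ketone delivers oxygen to the face syn to the a1 substituent, giving a5 (S) and a6 (R). The reagent has to override a modest substrate preference for the other face.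

Compound list
1 | (1S,2S,4R)-1-methyl-4-(prop-1-en-2-yl)cyclohexane-1,2-diol | CC(=C)[C@@H]1CC[C@](C)(O)[C@@H](O)C1 | starting material
2 | (3aS,6R,7aS)-3a-methyl-6-(prop-1-en-2-yl)hexahydro-1,3,2-benzodioxathiole 2-oxide (both configurations at sulfur) | CC(=C)[C@@H]1CC[C@]2(C)OS(=O)O[C@H]2C1 | intermediate (not isolated)
3 | (3aS,6R,7aS)-3a-methyl-6-(prop-1-en-2-yl)hexahydro-1,3,2-benzodioxathiole 2,2-dioxide | CC(=C)[C@@H]1CC[C@]2(C)OS(=O)(=O)O[C@H]2C1 | intermediate
4 | lithium (1S,2R,4R)-2-bromo-1-methyl-4-(prop-1-en-2-yl)cyclohexyl sulfate | CC(=C)[C@@H]1CC[C@](C)(OS(=O)(=O)[O-])[C@H](Br)C1.[Li+] | intermediate (not isolated)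
5 | (1S,2R,4R)-2-bromo-1-methyl-4-(prop-1-en-2-yl)cyclohexan-1-ol | CC(=C)[C@@H]1CC[C@](C)(O)[C@H](Br)C1 | intermediate
6 | {[(1S,2R,4R)-2-bromo-1-methyl-4-(prop-1-en-2-yl)cyclohexyl]oxy}triethylsilane | CC(=C)[C@@H]1CC[C@](C)(O[Si](CC)(CC)CC)[C@H](Br)C1 | intermediate
7 | 2-[(1R,3R,4S)-3-bromo-4-methyl-4-(triethylsilyloxy)cyclohexyl]prop-2-en-1-ol | OCC(=C)[C@@H]1CC[C@](C)(O[Si](CC)(CC)CC)[C@H](Br)C1 | intermediate
8 | {[(1S,2R,4R)-2-bromo-4-{3-[(1-ethoxyethenyl)oxy]prop-1-en-2-yl}-1-methylcyclohexyl]oxy}triethylsilane | C=C(OCC)OCC(=C)[C@@H]1CC[C@](C)(O[Si](CC)(CC)CC)[C@H](Br)C1 | intermediate (not isolated)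
9 | ethyl 4-[(1R,3R,4S)-3-bromo-4-methyl-4-(triethylsilyloxy)cyclohexyl]pent-4-enoate | CCOC(=O)CCC(=C)[C@@H]1CC[C@](C)(O[Si](CC)(CC)CC)[C@H](Br)C1 | intermediate
10 | 4-[(1R,3R,4S)-3-bromo-4-methyl-4-(triethylsilyloxy)cyclohexyl]pent-4-enal | O=CCCC(=C)[C@@H]1CC[C@](C)(O[Si](CC)(CC)CC)[C@H](Br)C1 | intermediate
11 | ethyl glyoxylate | CCOC(=O)C=O | starting material
12 | 1-(triphenylphosphoranylidene)butan-2-one | CCC(=O)C=P(c1ccccc1)(c1ccccc1)c1ccccc1 | starting material
13 | ethyl (E)-4-oxohex-2-enoate | CCC(=O)/C=C/C(=O)OCC | intermediate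
14 | ethyl (2S,3R)-5-[(1R,3R,4S)-3-bromo-4-methyl-4-(triethylsilyloxy)cyclohexyl]-3-formyl-2-(2-oxobutyl)hex-5-enoate | O=C[C@H](CC(=C)[C@@H]1CC[C@](C)(O[Si](CC)(CC)CC)[C@H](Br)C1)[C@@H](C(=O)OCC)CC(=O)CC | intermediate (not isolated)
15 | ethyl (1S,2R)-2-{2-[(1R,3R,4S)-3-bromo-4-methyl-4-(triethylsilyloxy)cyclohexyl]prop-2-en-1-yl}-3-hydroxy-4-methyl-5-oxocyclohexane-1-carboxylate (epimers at C3 and C4) | C=C(C[C@@H]1[C@@H](C(=O)OCC)CC(=O)C(C)C1O)[C@@H]1CC[C@](C)(O[Si](CC)(CC)CC)[C@H](Br)C1 | intermediate (not isolated)
16 | ethyl (1S,2S)-2-{2-[(1R,3R,4S)-3-bromo-4-methyl-4-(triethylsilyloxy)cyclohexyl]prop-2-en-1-yl}-4-methyl-5-oxocyclohex-3-ene-1-carboxylate | C=C(C[C@@H]1[C@@H](C(=O)OCC)CC(=O)C(C)=C1)[C@@H]1CC[C@](C)(O[Si](CC)(CC)CC)[C@H](Br)C1 | intermediate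
17 | ethyl (1S,2S,5R)-2-{2-[(1R,3R,4S)-3-bromo-4-methyl-4-(triethylsilyloxy)cyclohexyl]prop-2-en-1-yl}-5-hydroxy-4-methylcyclohex-3-ene-1-carboxylate | C=C(C[C@@H]1[C@@H](C(=O)OCC)C[C@@H](O)C(C)=C1)[C@@H]1CC[C@](C)(O[Si](CC)(CC)CC)[C@H](Br)C1 | intermediate
18 | ethyl (1S,2S,5R)-2-{2-[(1R,3R,4S)-3-bromo-4-methyl-4-(triethylsilyloxy)cyclohexyl]prop-2-en-1-yl}-5-[(methoxycarbonyl)oxy]-4-methylcyclohex-3-ene-1-carboxylate | C=C(C[C@@H]1[C@@H](C(=O)OCC)C[C@@H](OC(=O)OC)C(C)=C1)[C@@H]1CC[C@](C)(O[Si](CC)(CC)CC)[C@H](Br)C1 | intermediate
19 | ethyl (1S,2S)-2-{2-[(1R,3R,4S)-3-bromo-4-methyl-4-(triethylsilyloxy)cyclohexyl]prop-2-en-1-yl}-4-methylcyclohex-3-ene-1-carboxylate | C=C(C[C@@H]1[C@@H](C(=O)OCC)CCC(C)=C1)[C@@H]1CC[C@](C)(O[Si](CC)(CC)CC)[C@H](Br)C1 | intermediate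
20 | (1S,2S)-2-{2-[(1R,3R,4S)-3-bromo-4-methyl-4-(triethylsilyloxy)cyclohexyl]prop-2-en-1-yl}-N-methoxy-N,4-dimethylcyclohex-3-ene-1-carboxamide | C=C(C[C@@H]1[C@@H](C(=O)N(C)OC)CCC(C)=C1)[C@@H]1CC[C@](C)(O[Si](CC)(CC)CC)[C@H](Br)C1 | intermediate
21 | 1-[(1S,2S)-2-{2-[(1R,3R,4S)-3-bromo-4-methyl-4-(triethylsilyloxy)cyclohexyl]prop-2-en-1-yl}-4-methylcyclohex-3-en-1-yl]ethan-1-one | C=C(C[C@@H]1[C@@H](C(C)=O)CCC(C)=C1)[C@@H]1CC[C@](C)(O[Si](CC)(CC)CC)[C@H](Br)C1 | intermediate
22 | triethyl{[(1S,2R,4R)-2-bromo-1-methyl-4-{3-[(1S,6S)-3-methyl-6-(prop-1-en-2-yl)cyclohex-2-en-1-yl]prop-1-en-2-yl}cyclohexyl]oxy}silane | C=C(C[C@@H]1[C@@H](C(=C)C)CCC(C)=C1)[C@@H]1CC[C@](C)(O[Si](CC)(CC)CC)[C@H](Br)C1 | intermediate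
23 | (1S,2R,4R)-2-bromo-1-methyl-4-{3-[(1S,6S)-3-methyl-6-(prop-1-en-2-yl)cyclohex-2-en-1-yl]prop-1-en-2-yl}cyclohexan-1-ol | C=C(C[C@@H]1[C@@H](C(=C)C)CCC(C)=C1)[C@@H]1CC[C@](C)(O)[C@H](Br)C1 | intermediate
24 | (1S,2R,4R)-2-bromo-1-methyl-4-{3-[(1R,2R,3S,6S)-6-methyl-3-(prop-1-en-2-yl)-7-oxabicyclo[4.1.0]heptan-2-yl]prop-1-en-2-yl}cyclohexan-1-ol | C=C(C[C@@H]1[C@@H](C(=C)C)CC[C@]2(C)O[C@H]12)[C@@H]1CC[C@](C)(O)[C@H](Br)C1 | target

Total step count: 16. Longest linear sequence: 15 steps (steps 1–6 and 8–16); step 7 is a one-step side branch.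

Steps least certain to work

Step 8 (key step). The main danger is loss of configurational purity at a1: adduct 14 remains an enolisable aldehyde while the amine is present and while acid is closing the ring. The doubly activated alkene of 13 can also hold the catalyst reversibly and slow turnover, and the acid stage may loosen the silyl ether. Fallback: separate enamine formation, C–C bond formation and ring closure. Aldehyde 10 is condensed with (S)-2-(methoxymethyl)pyrrolidine over molecular sieves to the preformed enamine (S)-1-{(1E)-4-[(1R,3R,4S)-3-bromo-4-methyl-4-(triethylsilyloxy)cyclohexyl]penta-1,4-dien-1-yl}-2-(methoxymethyl)pyrrolidine F1. F1 is added to 13 at low temperature with no free amine or acid present, and buffered aqueous acetic acid then releases 14. On steric grounds the (S) auxiliary should expose the same enamine face; if not, its enantiomer is used. Adduct 14 is cyclised at once in a separate flask with dibenzylammonium trifluoroacetate, and the route is rejoined at 16.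

Step 2 (with step 1, which feeds it). The displacement may be slow or may be overtaken by elimination. Carbon b5 is next to a quaternary carbon, and the trans-fused sulfate forces the isopropenyl group axial, on the same side as the incoming bromide. In step 1 the oxidant may also attack the isopropenyl alkene if contact is prolonged. Fallback: avoid the cyclic sulfate. Diol 1 is silylated twice (Et3SiOSO2CF3, 2,6-lutidine) to the bis(triethylsilyl) ether F2. The secondary silyl ether is removed selectively (pyridinium p-toluenesulfonate, MeOH, 0 °C) to give (1S,2S,5R)-2-methyl-5-(prop-1-en-2-yl)-2-(triethylsilyloxy)cyclohexan-1-ol F3. The axial secondary hydroxyl of F3 is then replaced with inversion under Appel conditions for hindered carbinols (CBr4, (n-C8H17)3P, toluene, 70 °C), where bromide attacks from the equatorial direction. This rejoins the route at 6.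

Step 11. Hydride may be delivered to a6 instead of a4, which moves the alkene to a4=a5, or the allyl complex may lose a proton to give a diene. Both allyl termini are secondary, and the preference rests only on the steric difference between their neighbours. Fallback: a sequence whose regiochemistry is fixed by mechanism, starting from enone 16. Nucleophilic epoxidation (t-BuOOH, DBU) gives the epoxy ketone ethyl (1S,2R,3S,6S)-2-[2-(RB)prop-2-en-1-yl]-6-methyl-5-oxo-7-oxabicyclo[4.1.0]heptane-3-carboxylate F4. Wharton rearrangement (N2H4·H2O, AcOH, MeOH) gives the transposed allylic alcohol ethyl (1S,5S,6R)-6-[2-(RB)prop-2-en-1-yl]-5-hydroxy-4-methylcyclohex-3-ene-1-carboxylate F5, with the hydroxyl on a6 and the alkene at a4=a5. Mitsunobu displacement with 2-nitrobenzenesulfonylhydrazide (PPh3, diethyl azodicarboxylate) then forms the allylic diazene, which loses N2 with hydrogen transfer to a4 and returns the alkene to a5=a6. This rejoins the route at 19.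

Step 16. Poor facial selectivity is the most likely failure. A cyclohexene with a pseudo-equatorial allylic substituent is attacked slightly more easily on the face away from it, so the catalyst works against the substrate. Some epoxidation of the 1,1-disubstituted alkenes is the second risk. A halohydrin detour does not help: trans-diaxial, Markovnikov opening of the bromonium ion leads to the wrong epoxide. Fallback: give up face control in the oxidation and recover it by separation and recycling. Silyl ether 22 is epoxidised with dimethyldioxirane in acetone at −20 °C. The product is the triethylsilyl ether of 24, F6, together with its a5,a6-epimeric epoxide F7, and the two are separated by chromatography. F7 is returned to 22 by stereospecific deoxygenation (Ph3P=Se, CF3CO2H, CH2Cl2). F6 is desilylated under the buffered fluoride conditions of step 15, which rejoins the route at 24.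

Further compounds
F1 | step 8 | (S)-1-{(1E)-4-[(1R,3R,4S)-3-bromo-4-methyl-4-(triethylsilyloxy)cyclohexyl]penta-1,4-dien-1-yl}-2-(methoxymethyl)pyrrolidine | COC[C@@H]1CCCN1/C=C/CC(=C)[C@@H]1CC[C@](C)(O[Si](CC)(CC)CC)[C@H](Br)C1
F2 | step 2 | {[(1S,2S,4R)-1-methyl-4-(prop-1-en-2-yl)cyclohexane-1,2-diyl]bis(oxy)}bis(triethylsilane) | CC(=C)[C@@H]1CC[C@](C)(O[Si](CC)(CC)CC)[C@@H](O[Si](CC)(CC)CC)C1
F3 | step 2 | (1S,2S,5R)-2-methyl-5-(prop-1-en-2-yl)-2-(triethylsilyloxy)cyclohexan-1-ol | CC(=C)[C@@H]1CC[C@](C)(O[Si](CC)(CC)CC)[C@@H](O)C1
F4 | step 11 | ethyl (1S,2R,3S,6S)-2-{2-[(1R,3R,4S)-3-bromo-4-methyl-4-(triethylsilyloxy)cyclohexyl]prop-2-en-1-yl}-6-methyl-5-oxo-7-oxabicyclo[4.1.0]heptane-3-carboxylate | C=C(C[C@@H]1[C@@H](C(=O)OCC)CC(=O)[C@@]2(C)O[C@@H]12)[C@@H]1CC[C@](C)(O[Si](CC)(CC)CC)[C@H](Br)C1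
F5 | step 11 | ethyl (1S,5S,6R)-6-{2-[(1R,3R,4S)-3-bromo-4-methyl-4-(triethylsilyloxy)cyclohexyl]prop-2-en-1-yl}-5-hydroxy-4-methylcyclohex-3-ene-1-carboxylate | C=C(C[C@@H]1[C@@H](C(=O)OCC)CC=C(C)[C@H]1O)[C@@H]1CC[C@](C)(O[Si](CC)(CC)CC)[C@H](Br)C1
F6 | step 16 | triethyl{[(1S,2R,4R)-2-bromo-1-methyl-4-{3-[(1R,2R,3S,6S)-6-methyl-3-(prop-1-en-2-yl)-7-oxabicyclo[4.1.0]heptan-2-yl]prop-1-en-2-yl}cyclohexyl]oxy}silane | C=C(C[C@@H]1[C@@H](C(=C)C)CC[C@]2(C)O[C@H]12)[C@@H]1CC[C@](C)(O[Si](CC)(CC)CC)[C@H](Br)C1
F7 | step 16 | triethyl{[(1S,2R,4R)-2-bromo-1-methyl-4-{3-[(1S,2R,3S,6R)-6-methyl-3-(prop-1-en-2-yl)-7-oxabicyclo[4.1.0]heptan-2-yl]prop-1-en-2-yl}cyclohexyl]oxy}silane | C=C(C[C@@H]1[C@@H](C(=C)C)CC[C@@]2(C)O[C@@H]12)[C@@H]1CC[C@](C)(O[Si](CC)(CC)CC)[C@H](Br)C1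
A1 | alternative 1 | 2-[(1S,6S)-3-methyl-6-(prop-1-en-2-yl)cyclohex-2-en-1-yl]acetic acid | OC(=O)C[C@@H]1[C@@H](C(=C)C)CCC(C)=C1
A2 | alternative 1 | (3aR,4S,7R,7aR)-7-iodo-7-methyl-4-(prop-1-en-2-yl)hexahydro-1-benzofuran-2(3H)-one | O=C1C[C@@H]2[C@@H](C(=C)C)CC[C@@](C)(I)[C@@H]2O1
A3 | alternative 2 | 1-methoxy-4-({[(2S,3S)-6-methyl-2-[(1E)-prop-1-en-1-yl]-3-(prop-1-en-2-yl)hept-6-en-1-yl]oxy}methyl)benzene | COc1ccc(COC[C@@H](/C=C/C)[C@@H](C(=C)C)CCC(C)=C)cc1
A4 | alternative 2 | 1-methoxy-4-({[(1S,6S)-3-methyl-6-(prop-1-en-2-yl)cyclohex-2-en-1-yl]methoxy}methyl)benzene | COc1ccc(COC[C@@H]2[C@@H](C(=C)C)CCC(C)=C2)cc1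
A5 | alternative 3 | 1-[(1S,6S)-3-methyl-6-(prop-1-en-2-yl)cyclohex-2-en-1-yl]but-3-en-2-one | C=CC(=O)C[C@@H]1[C@@H](C(=C)C)CCC(C)=C1
A6 | alternative 3 | 2-(trimethylsilyloxy)buta-1,3-diene | C=CC(=C)O[Si](C)(C)C
A7 | alternative 3 | 2-[(1S,6S)-3-methyl-6-(prop-1-en-2-yl)cyclohex-2-en-1-yl]-1-[(1R)-4-(trimethylsilyloxy)cyclohex-3-en-1-yl]ethan-1-one (one b1 epimer drawn) | O=C(C[C@@H]1[C@@H](C(=C)C)CCC(C)=C1)[C@@H]1CCC(O[Si](C)(C)C)=CC1
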